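**Retrosynthetic overview**
1. Target 18 ⇒ triol 14: the oxolane C2–O bond is made last, in a redox-neutral cycloetherification that also sets C2.
2. 14 ⇒ trans keto lactone 12 by full reduction; the trans lactone pattern becomes the C3/C4-cis pattern of the oxolane.
3. 12 ⇒ acyl malonate lactone 10 (dealkoxycarbonylation) ⇒ cyclopropane lactone 6 + aryl Grignard 7 + aroyl chloride 8 in one pot.
4. 6 ⇒ dimethyl malonate 1 + (R)-epichlorohydrin 2, the only source of chirality (C4).
5. Ring order: cyclopropane and γ-lactone together in step 1 (both opened later), then the oxolane in step 5.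

Assumption: the SMILES is read as the (2R,3R,4R) oxolane with aryl, CH2OH and benzyl all on one face (all-cis, the C2 epimer of the lariciresinol pattern).

**Route**

Step 1
Reactants: 1 dimethyl malonate; 2 (R)-epichlorohydrin
Product: 6 methyl (1S,5R)-2-oxo-3-oxabicyclo[3.1.0]hexane-1-carboxylate, via chlorohydrin malonate 3 (not isolated), via epoxy malonate 4 (not isolated), via cyclopropyl carbinol diester 5 (not isolated)
Conditions: NaOMe (1.1 equiv), MeOH, 0 °C then reflux, 18 h
Reagents that add atoms: none
Why: Double alkylation/lactonisation cascade in which the malonate anion opens the epoxide at CH2, the alkoxide closes a new epoxide with loss of chloride (intramolecular Williamson), the malonate carbanion opens that epoxide 3-exo-tet with inversion at the stereocentre and the freed alkoxide lactonises onto the cis ester, so (R)-2 gives (1S,5R)-6 (typically about 95% ee).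

Step 2
Reactants: 6 methyl (1S,5R)-2-oxo-3-oxabicyclo[3.1.0]hexane-1-carboxylate; 7 (3,4-dimethoxyphenyl)magnesium bromide; 8 3,4,5-trimethoxybenzoyl chloride
Product: 10 methyl (3S,4R)-4-(3,4-dimethoxybenzyl)-2-oxo-3-(3,4,5-trimethoxybenzoyl)oxolane-3-carboxylate, via magnesium enolate 9 (not isolated)
Conditions: 7 (1.3 equiv), CuI (20 mol %), THF, −30 to 0 °C; then 8 (1.7 equiv), 0 °C to rt
Reagents that add atoms: none
Why: Cuprate homo-conjugate (SN2-type) opening of the doubly activated cyclopropane at its unsubstituted CH2 leaves the C5 stereocentre untouched (it becomes C4 of the lactone, R) and gives a chelated magnesium malonate enolate that undergoes Claisen-type C-acylation by 8 anti to the benzyl group; the quaternary centre is erased in step 3, so its configuration is immaterial.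

Step 3
Reactants: 10 methyl (3S,4R)-4-(3,4-dimethoxybenzyl)-2-oxo-3-(3,4,5-trimethoxybenzoyl)oxolane-3-carboxylate
Product: 12 (3S,4R)-4-(3,4-dimethoxybenzyl)-3-(3,4,5-trimethoxybenzoyl)oxolan-2-one, via lithium carboxylate 11 (not isolated)
Conditions: LiCl (2 equiv), H2O (2 equiv), DMSO, 110 °C
Reagents that add atoms: none
Why: Krapcho dealkoxycarbonylation, in which chloride attacks the ester CH3 far faster than the β-branched lactone CH2, the triacylmethane carboxylate 11 loses CO2 easily, and protonation of the enolisable β-keto lactone places the aroyl group trans to the benzyl group under thermodynamic control (3S).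

Step 4
Reactants: 12 (3S,4R)-4-(3,4-dimethoxybenzyl)-3-(3,4,5-trimethoxybenzoyl)oxolan-2-one
Product: 14 (2R,3R)-2-(3,4-dimethoxybenzyl)-3-[hydroxy(3,4,5-trimethoxyphenyl)methyl]butane-1,4-diol (both carbinol epimers), via hydroxy lactone 13 (not isolated)
Conditions: LiBH4 (4 equiv), MeOH (4 equiv), THF, 0 °C to rt
Reagents that add atoms: none
Why: Borohydride reduction in which the aryl ketone goes first (giving both carbinol epimers, harmless because step 5 re-oxidises this carbon), which removes the acidity at C3 and locks the trans arrangement, after which LiBH4/MeOH reduces the lactone to the 1,4-diol without touching the aryl ethers.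

Step 5
Reactants: 14 (2R,3R)-2-(3,4-dimethoxybenzyl)-3-[hydroxy(3,4,5-trimethoxyphenyl)methyl]butane-1,4-diol (both carbinol epimers)
Product: 18 [(2R,3R,4R)-4-(3,4-dimethoxybenzyl)-2-(3,4,5-trimethoxyphenyl)oxolan-3-yl]methanol, via keto diol 15 (not isolated), via hemiketal 16 (not isolated), via oxocarbenium ion 17 (not isolated)
Conditions: {[(η5-Ph4C4CO)]2H}Ru2(CO)4(μ-H) (Shvo complex, 2 mol %), PhCO2H (20 mol %), toluene (0.05 M), 90 °C, sealed tube with small headspace, Ar
Reagents that add atoms: none
Why: Proposed new method: stereoconvergent hydrogen-borrowing cycloetherification, in which the Shvo complex dissociates into a zerovalent ruthenium cyclopentadienone species that dehydrogenates the benzylic carbinol of either epimer of 14 to ketone 15 and stores the hydrogen as the divalent ruthenium hydride/ligand O–H pair, 15 closes through its γ-hydroxyl (the β-hydroxyl would give a four-membered ring) to hemiketal 16 and so forms the C2–O ring bond, benzoic acid ionises 16 to the aryl-stabilised ion 17, and outer-sphere hydride return from ruthenium to the face anti to the cis-disposed C3 CH2OH and C4 benzyl groups leaves the aryl group cis to both (2R), with the sealed vessel keeping the hydrogen in the system; the closest known reaction types are Shvo-catalysed racemisation and hydrogen-borrowing amination of secondary alcohols, ruthenium hydride/acid reductive etherification of ketones with alcohols under H2, and the Et3SiH/BF3·OEt2 reduction of 2-aryl lactols to 2,3-cis oxolanes.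

**Compound list**
1 | dimethyl malonate | COC(=O)CC(=O)OC | starting material
2 | (R)-epichlorohydrin, (2R)-2-(chloromethyl)oxirane | ClC[C@H]1CO1 | starting material
3 | dimethyl 2-[(2R)-3-chloro-2-hydroxypropyl]propanedioate (present as sodium alkoxide, not isolated) | ClC[C@H](O)CC(C(=O)OC)C(=O)OC | intermediate
4 | dimethyl 2-{[(2R)-oxiran-2-yl]methyl}propanedioate (not isolated) | C1[C@H](O1)CC(C(=O)OC)C(=O)OC | intermediate
5 | dimethyl (2R)-2-(hydroxymethyl)cyclopropane-1,1-dicarboxylate (present as sodium alkoxide, not isolated) | COC(=O)C1(C(=O)OC)C[C@H]1CO | intermediate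
6 | methyl (1S,5R)-2-oxo-3-oxabicyclo[3.1.0]hexane-1-carboxylate | COC(=O)[C@]12C[C@H]1COC2=O | intermediate
7 | (3,4-dimethoxyphenyl)magnesium bromide (commercial THF solution, or from 4-bromoveratrole and Mg) | COc1ccc([Mg]Br)cc1OC | starting material
8 | 3,4,5-trimethoxybenzoyl chloride | COc1cc(C(=O)Cl)cc(OC)c1OC | starting material
9 | bromomagnesium enolate of methyl (4R)-4-(3,4-dimethoxybenzyl)-2-oxooxolane-3-carboxylate (not isolated) | COc1ccc(C[C@H]2COC(O[Mg]Br)=C2C(=O)OC)cc1OC | intermediate
10 | methyl (3S,4R)-4-(3,4-dimethoxybenzyl)-2-oxo-3-(3,4,5-trimethoxybenzoyl)oxolane-3-carboxylate | COC(=O)[C@]1(C(=O)c2cc(OC)c(OC)c(OC)c2)C(=O)OC[C@@H]1Cc1ccc(OC)c(OC)c1 | intermediate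
11 | lithium (3S,4R)-4-(3,4-dimethoxybenzyl)-2-oxo-3-(3,4,5-trimethoxybenzoyl)oxolane-3-carboxylate (not isolated) | [Li+].[O-]C(=O)[C@]1(C(=O)c2cc(OC)c(OC)c(OC)c2)C(=O)OC[C@@H]1Cc1ccc(OC)c(OC)c1 | intermediate
12 | (3S,4R)-4-(3,4-dimethoxybenzyl)-3-(3,4,5-trimethoxybenzoyl)oxolan-2-one (trans) | COc1ccc(C[C@H]2COC(=O)[C@@H]2C(=O)c2cc(OC)c(OC)c(OC)c2)cc1OC | intermediate
13 | (3S,4R)-4-(3,4-dimethoxybenzyl)-3-[hydroxy(3,4,5-trimethoxyphenyl)methyl]oxolan-2-one (trans, both carbinol epimers, not isolated) | COc1ccc(C[C@H]2COC(=O)[C@@H]2C(O)c2cc(OC)c(OC)c(OC)c2)cc1OC | intermediate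
14 | (2R,3R)-2-(3,4-dimethoxybenzyl)-3-[hydroxy(3,4,5-trimethoxyphenyl)methyl]butane-1,4-diol (both carbinol epimers) | COc1ccc(C[C@@H](CO)[C@H](CO)C(O)c2cc(OC)c(OC)c(OC)c2)cc1OC | intermediate
15 | (2R,3R)-3-(3,4-dimethoxybenzyl)-4-hydroxy-2-(hydroxymethyl)-1-(3,4,5-trimethoxyphenyl)butan-1-one (not isolated) | COc1ccc(C[C@@H](CO)[C@H](CO)C(=O)c2cc(OC)c(OC)c(OC)c2)cc1OC | intermediate
16 | (3R,4R)-4-(3,4-dimethoxybenzyl)-3-(hydroxymethyl)-2-(3,4,5-trimethoxyphenyl)oxolan-2-ol (both anomers, not isolated) | COc1ccc(C[C@H]2COC(O)(c3cc(OC)c(OC)c(OC)c3)[C@H]2CO)cc1OC | intermediate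
17 | (3R,4R)-4-(3,4-dimethoxybenzyl)-3-(hydroxymethyl)-2-(3,4,5-trimethoxyphenyl)oxolan-2-ylium, oxocarbenium ion (not isolated) | COc1ccc(C[C@H]2C[O+]=C(c3cc(OC)c(OC)c(OC)c3)[C@H]2CO)cc1OC | intermediate
18 | [(2R,3R,4R)-4-(3,4-dimethoxybenzyl)-2-(3,4,5-trimethoxyphenyl)oxolan-3-yl]methanol | COc1ccc(C[C@H]2CO[C@@H](c3cc(OC)c(OC)c(OC)c3)[C@H]2CO)cc1OC | target

**Step count and risks**

Total steps: 5. Longest linear sequence: 5 (7 and 8 are bought). No protecting groups. C4 comes from 2 in step 1, C3 is set in step 3 and locked in step 4, C2 is set in step 5.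

The three steps most likely to fail:

Step 5, the new hydrogen-borrowing cyclisation. Possible failures are acid-promoted SN1 closure of the benzylic alcohol to the 2,3-trans isomer, epimerisation at C3 through the enol ether of 17, dehydrogenation of the primary alcohols (lactol, lactone or the other cyclic ether), and dehydration or retro-aldol loss from 15. The fallback uses known chemistry, sets out from 14 and comes back at 18. Activated MnO2 in CH2Cl2 at rt oxidises only the benzylic carbinol of both epimers, and keto diol 15 is isolated as its hemiketal 16. Et3SiH and BF3·OEt2 in CH2Cl2 at −78 °C then reduce ion 17 from the face anti to the C3 and C4 substituents, the established way to 2,3-cis 2-aryl oxolanes, and the low temperature suppresses C3 epimerisation. This costs one extra step and makes no compound outside the list.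

Step 2, the one-pot ring opening and enolate acylation. Enolate 9 is hindered and may O-acylate or react slowly, and surplus 7 consumes 8. The fallback sets out from 6 and comes back at 10. The ring opening is run alone with 7 and CuI and quenched with aqueous NH4Cl to give methyl (3S,4R)-4-(3,4-dimethoxybenzyl)-2-oxooxolane-3-carboxylate F1, which is isolated. Its copper-free sodium enolate (NaH, THF, 0 °C) is then C-acylated with 8 as a separate operation, so the two bond formations are decoupled.

Step 3, dealkoxycarbonylation of the triacylmethane 10. Chloride may open the lactone, or water may cleave the aroyl group (retro-Claisen). The fallback sets out from 6 and comes back at 13, removing the ester before the aryl ketone carbon is introduced. Ring opening and quench as above give F1, and Krapcho reaction of this simple malonate (LiCl, wet DMSO, 140 °C) gives (4R)-4-(3,4-dimethoxybenzyl)oxolan-2-one F2. Its enolate (LiN(SiMe3)2, THF, −78 °C) adds to commercial 3,4,5-trimethoxybenzaldehyde (COc1cc(C=O)cc(OC)c1OC) in a trans-selective aldol to hydroxy lactone 13, isolated as both carbinol epimers. The LiBH4 reduction of step 4 then takes 13 to 14; this costs one extra step and bypasses 10 and 12.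

**Further compounds**
F1 | step 2 | methyl (3S,4R)-4-(3,4-dimethoxybenzyl)-2-oxooxolane-3-carboxylate | COc1ccc(C[C@H]2COC(=O)[C@@H]2C(=O)OC)cc1OC
F2 | step 3 | (4R)-4-(3,4-dimethoxybenzyl)oxolan-2-one | COc1ccc(C[C@H]2COC(=O)C2)cc1OC
F0 | step 5 | none | none
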